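Time works against Kat here, so we hand over the flasks with a reckoning in time.

| setting | spring | winter | grey | blue | red | green |
|---|---|---|---|---|---|---|
| Sub | 0.37 mM | 2.9 mM | 1.0 mM | 0.30 mM | 0.50 mM | 2.0 mM |
| Oth | 0.12 mM (held) | 0.12 mM (held) | 0.12 mM (held) | 0.12 mM (held) | 0.12 mM (held) | 0.12 mM (held) |
| Kat | 0.38 mol% | 0.38 mol% | 0.38 mol% | 0.38 mol% | 0.38 mol% | 0.38 mol% |
| remark | run made earlier | run made earlier |  |  |  |  |
| time |  |  | 6.0 min | 6.0 min | 6.0 min | 6.0 min |

- spring (time / min: Prd / %, Sub / %): 0.833: 18.0, 82.2; 1.50: 28.9, 70.4; 2.50: 39.9, 60.4; 3.00: 42.7, 57.9; 4.00: 46.0, 54.3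
- winter (time / min: Prd / %, Sub / %): 0.333: 5.7, 94.6; 0.667: 11.9, 89.7; 1.33: 24.2, 75.6; 2.00: 35.0, 66.1; 4.00: 59.1, 40.9

(scatter of a reading: 0.5 percentage points)

- at the start none of Oth is in solution
- a reading or a percentage of Prd counts all its forms, free or not

* ranking by amount of Prd, in percent of the Sub charged, from high to low, at 6.0 min (grey / blue / red / green)
* the same order at 80 s (grey / blue / red / green)
* the amount of Prd, in percent of the Sub charged of the flask you put first, at 6.0 min
* the amount of Prd, in percent of the Sub charged of the flask you put last, at 6.0 min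

In the spring run, ln([Sub] charged / [Sub] left) grew by 0.153 from 1.50 min to 2.50 min, but by only 0.0642 from 3.00 min to 4.00 min, an equally long step begun 1.50 min later. We read this as Kat dying at first order, with a rate constant k of 0.580 min⁻¹, a loose reading given the scatter. If [Sub] falls pseudo-first-order in living Kat, the rate integrates: that logarithm equals B times (1 − exp(−kt)). Spring's last reading gives 0.677 for the catalyst budget B, the logarithm a charge of Kat spends over its whole life while the gas keeps up. At fixed mol%, and with the gas keeping up, we take B to scale with the [Sub] charged.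

| Flask | B | Prd at 6.0 min | Prd at 80 s |
|---|---|---|---|
| blue | 0.549 | 41.3% | 25.6% |
| red | 0.915 | 58.8% | 38.9% |
| grey | 1.83 | 83.0% | 62.7% |
| green | 3.66 | 97.1% | 86.1% |

Winter's steady climb reads as a gas supply of 0.503 mM min⁻¹. Blue and red start by asking less than that, 0.0955 mM min⁻¹ and 0.265 mM min⁻¹, while grey and green ask more, 1.06 mM min⁻¹ and 4.25 mM min⁻¹. So we take the table's values for grey and green as upper estimates, and at 80 s that supply reckons to 33.5% for green. We commit to grey, red, green, blue at 80 s, and to green, grey, red, blue at 6.0 min. Please leave the loading alone: at fixed [Sub] we take B to grow with the mol% of Kat.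

The forecast, reasoning that “the ceiling rises with concentration”, gave green > grey > red > blue at 6.0 min and red > blue > grey > green at 80 s, with 66% first and 46% last at 6.0 min.

The flasks give green > grey > red > blue at 6.0 min and grey > red > green > blue at 80 s, with 75.7% first and 43.8% last.

    Oth ⇌ Oth2, rate k1*(csat - [Oth2]) (kL = 0.0783 s⁻¹)
    Sub + Oth2 + Kat → Kat + Prd (k = 4.62 × 10⁷ L² mol⁻² s⁻¹)
    Kat → Zed (k = 0.00879 s⁻¹)
    Oth3 ⇌ Prd, rate k4*(cs4 - [Prd]) while solid is left; crystals form when [Prd] > cs4 (solubility = 0.0850 mM, k = 2.06 s⁻¹)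

At 6.0 min blue gives 43.8%, and green 75.7%, less than the 97.1% of its table row. At 3.00 min, Oth2, the dissolved gas, stood lower in green than in blue, at 0.0646 mM against 0.117 mM. Spent whole, blue's budget gives 42.2% Prd, and at 60.0 min blue holds 45.4% Prd.

For blue with 1.5 mol% of Kat, the budget becomes 2.17, which gives 87.8% Prd by 6.0 min. That flask gives 87.3% Prd, with 12.7% of the Sub left.

(The earlier runs and the new flask were generated by integration for an exercise; noise was put on by code.)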